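## Plan

- Numbering (halimane): decalin C1–C10 with C1=C10, C4 = C(CH3)2, C5 = ring-fusion CH, C8 = CH(CH3), C9 = quaternary; chain C11–C15 with C13 = CH(CH3) and C15 = ester carbon.
- Retrosynthesis: cut the glyceryl ester C–O; place a carbonyl helper on C2 and cut ring A at C4–C5 and C1=C10 (Michael/aldol retron) to a ring-B ketone and mesityl oxide; cut C9–CH3 and C8–CH3 (conjugate addition/enolate methylation) and C9–C11 (Negishi coupling).
- Forward: the chain iodide from methyl hydrogen (R)-3-methylglutarate is joined to 2-iodocyclohexenone, ring B receives its two methyl groups, ring A is annulated in one operation, the C2 carbonyl is reduced off through its dithiolane, and the methyl ester is exchanged for the 2-glyceryl ester.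
- Enabling feature: C10 is flanked by the quaternary C9, so a C10 ketone in ring B enolises only at C5; in ring A the gem-dimethyl carbon C4 lies β and C1 lies α′ to C2, which is the pattern mesityl oxide delivers.
- Stereochemistry: C13 from the chiral pool; C8 by ligand-controlled methyl addition; C9 by methylation anti to the C8 methyl; C5 in the annulation by attack anti to the axial C9 chain, which should also be the more stable epimer.

Key step: step 6

Remarks on the chemistry:
- Assumption: in step 4 the phosphoramidite antipode that gives the (R)-configured C8 is meant; the named antipode is a placeholder for whichever one does so.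
- Compounds 1, 4, 11 and 18 are taken as commercial.
- The descriptors of 3 and 5 are S only because iodine or zinc changes the CIP priorities; the C13 centre itself is never touched.

## Route

Step 1
Reactants: 1 methyl hydrogen (R)-3-methylglutarate
Product: 2 methyl (3R)-5-hydroxy-3-methylpentanoate
Conditions: BH3·SMe2, THF, −10 → 20 °C; then H2O
Reagents that add atoms: none
Why: Borane reduces a free carboxylic acid through its acyloxyborane much faster than an ester (chemoselective borane reduction), and the stereocentre is not involved.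

Step 2
Reactants: 2 methyl (3R)-5-hydroxy-3-methylpentanoate
Product: 3 methyl (3S)-5-iodo-3-methylpentanoate
Conditions: I2, PPh3, imidazole, CH2Cl2, 0 °C
Reagents that add atoms: iodine, II
Why: Appel-type iodination converts the primary alcohol into the iodide by SN2 displacement of the oxyphosphonium group under neutral conditions that should also forestall lactonisation of 2.

Step 3
Reactants: 3 methyl (3S)-5-iodo-3-methylpentanoate; 4 2-iodocyclohex-2-en-1-one
Product: 6 methyl (3R)-3-methyl-5-(6-oxocyclohex-1-en-1-yl)pentanoate, via alkylzinc iodide 5 (not isolated)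
Conditions: Zn dust (TMSCl/BrCH2CH2Br-activated), DMA, 40 °C; then 4, Pd(dba)2 (3 mol %), P(2-furyl)3 (12 mol %), THF/DMA, 20 °C
Reagents that add atoms: none
Why: Zinc insertion into a primary alkyl iodide tolerates the ester, and the Pd-catalysed Negishi coupling of alkylzinc halides with α-iodoenones is an established route to α-alkyl cycloalkenones.

Step 4
Reactants: 6 methyl (3R)-3-methyl-5-(6-oxocyclohex-1-en-1-yl)pentanoate
Product: 9 methyl (3R)-5-[(1R,2R)-1,2-dimethyl-6-oxocyclohexyl]-3-methylpentanoate, via aluminium enolate 7 (not isolated), via lithium aluminate enolate 8 (not isolated)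
Conditions: Me3Al (1.5 equiv), CuTC (5 mol %), (R)-binaphthol N,N-bis[(S)-1-phenylethyl]phosphoramidite (10 mol %), Et2O, −30 °C; then THF, MeLi (1.5 equiv), −78 °C; MeI, DMPU, −78 → 0 °C
Reagents that add atoms: trimethylaluminium, C[Al](C)C; iodomethane, CI
Why: Copper-catalysed asymmetric conjugate addition of Me3Al to an α-substituted cyclohexenone should set C8 under ligand control, and the regiodefined enolate, made nucleophilic as its aluminate, should be methylated at C9 on the face anti to the new C8 methyl, which places the C9 methyl trans and the chain cis to it.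

Step 5
Reactants: 9 methyl (3R)-5-[(1R,2R)-1,2-dimethyl-6-oxocyclohexyl]-3-methylpentanoate
Product: 10 methyl (3R)-5-[(1R,6R)-1,6-dimethyl-2-(trimethylsilyloxy)cyclohex-2-en-1-yl]-3-methylpentanoate
Conditions: TMSOTf, Et3N, CH2Cl2, 0 °C
Reagents that add atoms: trimethylsilyl trifluoromethanesulfonate, C[Si](C)(C)OS(=O)(=O)C(F)(F)F
Why: Soft enolisation with silyl triflate and amine silylates the ketone but not the ester, and because C9 is quaternary only the C5=C10 enol ether can form.

Step 6
Reactants: 10 methyl (3R)-5-[(1R,6R)-1,6-dimethyl-2-(trimethylsilyloxy)cyclohex-2-en-1-yl]-3-methylpentanoate; 11 mesityl oxide (4-methylpent-3-en-2-one)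
Product: 14 methyl (3R)-3-methyl-5-[(1R,2R,4aS)-1,2,5,5-tetramethyl-7-oxo-1,2,3,4,4a,5,6,7-octahydronaphthalen-1-yl]pentanoate, via 1,5-diketone 12 (not isolated), via aldol adduct 13 (not isolated)
Conditions: 11 (1.5 equiv), TiCl4 (2.2 equiv), CH2Cl2, −78 °C; H2O quench, crude; then TsOH·H2O (20 mol %), PhMe, 110 °C (Dean–Stark)
Reagents that add atoms: none
Why: TiCl4 activates mesityl oxide, whose β-carbon (C4) is attacked by C5 of enol ether 10 in a Mukaiyama–Michael addition to give 1,5-diketone 12, and acid then lets the terminal enol of the methyl ketone (C1) add to the C10 carbonyl and lose water, so that C4–C5 and C1=C10 arise in one telescoped operation. The closest known reaction type is the Robinson annulation in its silyl enol ether/Lewis acid variant, the same Michael–aldol condensation that turns acetone and mesityl oxide into isophorone. Ring A closes by a 6-(enolendo)-exo-trig aldol addition helped by the gem-dimethyl effect of C4, and dehydration of aldol 13 is driven by conjugation with the C2 carbonyl helper, which steps 7 and 8 remove. The only new stereocentre, C5, should be set by attack of the bulky electrophile anti to the pseudoaxial C9 chain on the half-chair of 10 that keeps the C8 methyl equatorial; this is also the epimer with C4 and the C8 methyl both equatorial on ring B, so acid-mediated enolisation at C5 should only reinforce it. Regioselectivity needs no extra control: C9 is quaternary, so C10 enolises only towards C5, and of the two enols of the methyl ketone only the C1 terminus can reach C10 through a six-membered transition state.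

Step 7
Reactants: 14 methyl (3R)-3-methyl-5-[(1R,2R,4aS)-1,2,5,5-tetramethyl-7-oxo-1,2,3,4,4a,5,6,7-octahydronaphthalen-1-yl]pentanoate
Product: 15 1,3-dithiolane (ethylene dithioketal at C2) of 14, ring double bond C1=C10 retained
Conditions: HSCH2CH2SH, BF3·OEt2 (cat.), CH2Cl2, 0 → 20 °C
Reagents that add atoms: ethane-1,2-dithiol, SCCS
Why: Lewis acid-catalysed dithioketalisation of the enone carbonyl, a reaction type in which the conjugated double bond of ring-fused cyclohexenones stays in place (unlike O-ketalisation), turns the C2 helper into a group that can be reduced off while the ester is inert.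

Step 8
Reactants: 15 1,3-dithiolane of 14
Product: 16 methyl (3R)-3-methyl-5-[(1R,2R,4aS)-1,2,5,5-tetramethyl-1,2,3,4,4a,5,6,7-octahydronaphthalen-1-yl]pentanoate
Conditions: Raney Ni (W-2, acetone-deactivated), MeOH/THF, 50 °C
Reagents that add atoms: none
Why: Mozingo reductive desulfurisation replaces both C–S bonds by C–H, allylic dithiolanes of this type are known to give the alkene with the double bond unmoved, and the hindered trisubstituted C1=C10 bond should survive deactivated nickel.

Step 9
Reactants: 16 methyl (3R)-3-methyl-5-[(1R,2R,4aS)-1,2,5,5-tetramethyl-1,2,3,4,4a,5,6,7-octahydronaphthalen-1-yl]pentanoate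
Product: 17 (3R)-3-methyl-5-[(1R,2R,4aS)-1,2,5,5-tetramethyl-1,2,3,4,4a,5,6,7-octahydronaphthalen-1-yl]pentanoic acid
Conditions: LiOH, THF/MeOH/H2O, 40 °C; 1 M HCl
Reagents that add atoms: water (delivered as hydroxide), O
Why: Saponification of an unhindered methyl ester by acyl–oxygen cleavage cannot affect C13 (β to the carbonyl) or the isolated alkene.

Step 10
Reactants: 17 (3R)-3-methyl-5-[(1R,2R,4aS)-1,2,5,5-tetramethyl-1,2,3,4,4a,5,6,7-octahydronaphthalen-1-yl]pentanoic acid; 18 cis-2-phenyl-1,3-dioxan-5-ol (1,3-O-benzylideneglycerol)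
Product: 19 cis-2-phenyl-1,3-dioxan-5-yl (3R)-3-methyl-5-[(1R,2R,4aS)-1,2,5,5-tetramethyl-1,2,3,4,4a,5,6,7-octahydronaphthalen-1-yl]pentanoate
Conditions: DCC, DMAP (10 mol %), CH2Cl2, 0 → 20 °C
Reagents that add atoms: none
Why: Steglich esterification acylates the secondary hydroxyl, and the benzylidene acetal masks both primary hydroxyls of glycerol so that only O-2 can be esterified.

Step 11
Reactants: 19 cis-2-phenyl-1,3-dioxan-5-yl ester of 17
Product: 21 1,3-dihydroxypropan-2-yl (3R)-3-methyl-5-[(1R,2R,4aS)-1,2,5,5-tetramethyl-1,2,3,4,4a,5,6,7-octahydronaphthalen-1-yl]pentanoate, via cyclic borate 20 (not isolated)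
Conditions: B(OH)3, B(OEt)3, 100 °C; then H2O/Et2O, 0 °C
Reagents that add atoms: none
Why: Boric acid-mediated transacetalisation removes the benzylidene group and holds the freed 1,3-diol as its borate, which is hydrolysed cold and near neutral, so the 2→1 acyl shift typical of 2-monoacylglycerols should be suppressed and the alkene is untouched.

## Compound list

1 | methyl hydrogen (R)-3-methylglutarate | C[C@H](CC(=O)O)CC(=O)OC | starting material
2 | methyl (3R)-5-hydroxy-3-methylpentanoate | C[C@H](CCO)CC(=O)OC | intermediate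
3 | methyl (3S)-5-iodo-3-methylpentanoate | C[C@H](CCI)CC(=O)OC | intermediate
4 | 2-iodocyclohex-2-en-1-one | O=C1CCCC=C1I | starting material
5 | [(3S)-5-methoxy-3-methyl-5-oxopentyl]zinc iodide | C[C@H](CC[Zn]I)CC(=O)OC | intermediate
6 | methyl (3R)-3-methyl-5-(6-oxocyclohex-1-en-1-yl)pentanoate | C[C@H](CCC1=CCCCC1=O)CC(=O)OC | intermediate
7 | methyl (3R)-5-[(6R)-2-(dimethylalumanyloxy)-6-methylcyclohex-1-en-1-yl]-3-methylpentanoate | C[C@H](CCC1=C(O[Al](C)C)CCC[C@H]1C)CC(=O)OC | intermediate
8 | lithium trimethylaluminate of the same enolate | [Li+].C[C@H](CCC1=C(O[Al-](C)(C)C)CCC[C@H]1C)CC(=O)OC | intermediate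
9 | methyl (3R)-5-[(1R,2R)-1,2-dimethyl-6-oxocyclohexyl]-3-methylpentanoate | C[C@H](CC[C@@]1(C)C(=O)CCC[C@H]1C)CC(=O)OC | intermediate
10 | methyl (3R)-5-[(1R,6R)-1,6-dimethyl-2-(trimethylsilyloxy)cyclohex-2-en-1-yl]-3-methylpentanoate | C[C@H](CC[C@@]1(C)C(O[Si](C)(C)C)=CCC[C@H]1C)CC(=O)OC | intermediate
11 | mesityl oxide (4-methylpent-3-en-2-one) | CC(C)=CC(C)=O | starting material
12 | methyl (3R)-5-[(1R,2R,5S)-1,2-dimethyl-5-(2-methyl-4-oxopentan-2-yl)-6-oxocyclohexyl]-3-methylpentanoate | C[C@H](CC[C@@]1(C)C(=O)[C@H](C(C)(C)CC(C)=O)CC[C@H]1C)CC(=O)OC | intermediate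
13 | methyl (3R)-5-[(1R,2R,4aS)-8a-hydroxy-1,2,5,5-tetramethyl-7-oxodecahydronaphthalen-1-yl]-3-methylpentanoate (C8a not defined) | C[C@H](CC[C@@]1(C)C2(O)CC(=O)CC(C)(C)[C@@H]2CC[C@H]1C)CC(=O)OC | intermediate
14 | methyl (3R)-3-methyl-5-[(1R,2R,4aS)-1,2,5,5-tetramethyl-7-oxo-1,2,3,4,4a,5,6,7-octahydronaphthalen-1-yl]pentanoate | C[C@H](CC[C@@]1(C)C2=CC(=O)CC(C)(C)[C@@H]2CC[C@H]1C)CC(=O)OC | intermediate
15 | 1,3-dithiolane (ethylene dithioketal at C2) of 14 | C[C@H](CC[C@@]1(C)C2=CC3(SCCS3)CC(C)(C)[C@@H]2CC[C@H]1C)CC(=O)OC | intermediate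
16 | methyl (3R)-3-methyl-5-[(1R,2R,4aS)-1,2,5,5-tetramethyl-1,2,3,4,4a,5,6,7-octahydronaphthalen-1-yl]pentanoate | C[C@H](CC[C@@]1(C)C2=CCCC(C)(C)[C@@H]2CC[C@H]1C)CC(=O)OC | intermediate
17 | (3R)-3-methyl-5-[(1R,2R,4aS)-1,2,5,5-tetramethyl-1,2,3,4,4a,5,6,7-octahydronaphthalen-1-yl]pentanoic acid | C[C@H](CC[C@@]1(C)C2=CCCC(C)(C)[C@@H]2CC[C@H]1C)CC(=O)O | intermediate
18 | cis-2-phenyl-1,3-dioxan-5-ol | O[C@H]1CO[C@@H](c2ccccc2)OC1 | starting material
19 | cis-2-phenyl-1,3-dioxan-5-yl ester of 17 | C[C@H](CC[C@@]1(C)C2=CCCC(C)(C)[C@@H]2CC[C@H]1C)CC(=O)O[C@H]1CO[C@@H](c2ccccc2)OC1 | intermediate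
20 | 2-hydroxy-1,3,2-dioxaborinan-5-yl ester of 17 | C[C@H](CC[C@@]1(C)C2=CCCC(C)(C)[C@@H]2CC[C@H]1C)CC(=O)OC1COB(O)OC1 | intermediate
21 | 1,3-dihydroxypropan-2-yl (3R)-3-methyl-5-[(1R,2R,4aS)-1,2,5,5-tetramethyl-1,2,3,4,4a,5,6,7-octahydronaphthalen-1-yl]pentanoate | C[C@H](CC[C@@]1(C)C2=CCCC(C)(C)[C@@H]2CC[C@H]1C)CC(=O)OC(CO)CO | target

## Count and risks

Total step count: 11. Longest linear sequence: 11 steps (1 → 21).

Steps most likely to fail:

1. Step 6. Bond formation between the neopentyl-type enol ether carbon C5 and the fully substituted β-carbon of mesityl oxide may stall or divert to 1,2-addition. The adduct may also revert by retro-Michael cleavage before the hindered C10 carbonyl is attacked, and face selectivity at C5 may be incomplete. Fallback: the bonds around C4 would be built in the opposite order. Setting out from 10, a Mukaiyama aldol addition to acetone (TiCl4, CH2Cl2, −78 °C) would give the β-hydroxy ketone F1. Acid-mediated dehydration would give the isopropylidene ketone F2, a fixed s-cis exocyclic enone. Conjugate addition of the small nucleophile 2-(trimethylsilyloxy)propene (TiCl4) to C4, then protonation at C5, would rejoin the route at 12, which is closed to 14 as in step 6.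

2. Step 4. Methyl transfer to the α-branched enone may proceed with incomplete enantiofacial control. The enolate may also be acylated intramolecularly by the ester, or exchange protons before it is methylated. Fallback: C8 would be set by hydride delivery instead of methyl delivery. Setting out from 3, the alkylzinc 5 would be coupled (Negishi) with 2-iodo-3-methylcyclohex-2-en-1-one F3, made by α-iodination of 3-methylcyclohex-2-en-1-one, to give the tetrasubstituted enone F4. Copper hydride-catalysed asymmetric conjugate reduction (Cu(OAc)2, DTBM-SEGPHOS antipode as required, Ph2SiH2) would give the silyl enol ether F5 with C8 in place. Fluoride-promoted methylation (TBAT, MeI) anti to the C8 methyl, without any organolithium, would come back to the route at 9.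

3. Step 8. Desulfurisation on nickel may be accompanied by migration or saturation of the C1=C10 double bond. Fallback: the C2 oxygen would be removed by allylic substitution with hydride. Setting out from 14, Luche reduction (NaBH4, CeCl3, MeOH) would give the allylic alcohol F6, and ClCO2Me/pyridine the allylic methyl carbonate F7. Pd(PPh3)4 with NaBH4 in THF should then deliver hydride to the less hindered C2 terminus of the π-allyl complex, which leaves the double bond at C1=C10 and comes back to the route at 16.

## Further compounds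

F1 | step 6 | methyl (3R)-5-[(1R,2R)-5-(2-hydroxypropan-2-yl)-1,2-dimethyl-6-oxocyclohexyl]-3-methylpentanoate (C5 not defined) | C[C@H](CC[C@@]1(C)C(=O)C(C(C)(C)O)CC[C@H]1C)CC(=O)OC
F2 | step 6 | methyl (3R)-5-[(1R,2R)-1,2-dimethyl-6-oxo-5-(propan-2-ylidene)cyclohexyl]-3-methylpentanoate | C[C@H](CC[C@@]1(C)C(=O)C(=C(C)C)CC[C@H]1C)CC(=O)OC
F3 | step 4 | 2-iodo-3-methylcyclohex-2-en-1-one | CC1=C(I)C(=O)CCC1
F4 | step 4 | methyl (3R)-3-methyl-5-(2-methyl-6-oxocyclohex-1-en-1-yl)pentanoate | C[C@H](CCC1=C(C)CCCC1=O)CC(=O)OC
F5 | step 4 | methyl (3R)-5-[(6R)-2-(diphenylsilyloxy)-6-methylcyclohex-1-en-1-yl]-3-methylpentanoate | C[C@H](CCC1=C(O[SiH](c2ccccc2)c2ccccc2)CCC[C@H]1C)CC(=O)OC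
F6 | step 8 | methyl (3R)-5-[(1R,2R,4aS)-7-hydroxy-1,2,5,5-tetramethyl-1,2,3,4,4a,5,6,7-octahydronaphthalen-1-yl]-3-methylpentanoate (C7 not defined) | C[C@H](CC[C@@]1(C)C2=CC(O)CC(C)(C)[C@@H]2CC[C@H]1C)CC(=O)OC
F7 | step 8 | methyl carbonate of F6 | C[C@H](CC[C@@]1(C)C2=CC(OC(=O)OC)CC(C)(C)[C@@H]2CC[C@H]1C)CC(=O)OC
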